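**Assumptions:** the target has no stereocentres (it is achiral), so "single enantiomer" is read as the single geometric isomer given (Z side-chain alkene, E enone). Ketone 1 and aldehyde 8 are taken as catalogue items.

## Retrosynthetic overview

1. Target ⇐ fluoride removal of an aryl TBS ether and of a diisopropylsilylene bridging O4' and the tertiary carbinol oxygen (this bridge masks the acid-labile Z-hydroxyalkenyl phenol until the end).
2. E-enone ⇐ Claisen–Schmidt condensation of the silylene-protected methyl ketone with 4-(TBSO)benzaldehyde.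
3. Aryl–vinyl bond and Z-alkene ⇐ silaketal-tethered 8-endo Heck cyclisation (new step) of an aryl iodide carrying an ArO–Si(iPr)2–O–CMe2–CH=CH2 tether.
4. Tethered iodide ⇐ 4'-O-silylation of 3'-iodo-2',4'-dihydroxy-6'-methoxyacetophenone with the chlorosilane from iPr2SiCl2 and 2-methylbut-3-en-2-ol; the iodide ⇐ iodination of the commercial acetophenone.
5. Rings: both benzene rings are purchased. The only ring formed is the temporary eight-membered 1,3,2-dioxasilocine (step 4), which is opened again in the last step.

## Route

**Step 1**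
Reactants: 1, 1-(2,4-dihydroxy-6-methoxyphenyl)ethan-1-one (2',4'-dihydroxy-6'-methoxyacetophenone)
Product: 2, 1-(2,4-dihydroxy-3-iodo-6-methoxyphenyl)ethan-1-one (iodine on the carbon between the two OH groups)
Conditions: BnMe3N·ICl2 (1.0 equiv), CaCO3, CH2Cl2–MeOH (5:2), 0 °C → rt
Reagents that add atoms: benzyltrimethylammonium dichloroiodate, `C[N+](C)(C)Cc1ccccc1.Cl[I-]Cl` (delivers I)
Why: Electrophilic aromatic iodination (SEAr); C3' is ortho to both free hydroxyls and unhindered, whereas C5' is shielded by the 6'-OMe methyl that the acetyl group pushes toward it, and one equivalent at low temperature limits di-iodination.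

**Step 2**
Reactants: 3, dichlorodi(propan-2-yl)silane; 4, 2-methylbut-3-en-2-ol
Product: 5, chloro[(2-methylbut-3-en-2-yl)oxy]di(propan-2-yl)silane
Conditions: 4, n-BuLi (1.0 equiv), THF, −78 °C; then add to 3 (1.5 equiv), −78 °C → rt; Kugelrohr distillation
Reagents that add atoms: dichlorodi(propan-2-yl)silane (3), `CC(C)[Si](Cl)(Cl)C(C)C`
Why: Nucleophilic substitution at silicon by the lithium tert-alkoxide; the bulk of the tert-alkoxy and isopropyl groups stops the reaction at mono-substitution.

**Step 3**
Reactants: 2, 1-(2,4-dihydroxy-3-iodo-6-methoxyphenyl)ethan-1-one; 5, chloro[(2-methylbut-3-en-2-yl)oxy]di(propan-2-yl)silane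
Product: 6, 1-[2-hydroxy-3-iodo-6-methoxy-4-({[(2-methylbut-3-en-2-yl)oxy]di(propan-2-yl)silyl}oxy)phenyl]ethan-1-one (mixed silaketal on O4'; 2'-OH free)
Conditions: 5 (1.2 equiv), imidazole (2.5 equiv), DMAP (5 mol %), CH2Cl2, 0 °C → rt
Reagents that add atoms: chlorosilane 5, `C=CC(C)(C)O[Si](Cl)(C(C)C)C(C)C`
Why: Phenol O-silylation (unsymmetrical silaketal formation); only the non-chelated, more acidic 4'-OH reacts, because the 2'-OH is tied up in the hydrogen bond to the ketone and flanked by I and acetyl.

**Step 4 (key step, new)**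
Reactants: 6, the tethered aryl iodide from step 3
Product: 7, 1-[(5Z)-7-hydroxy-9-methoxy-4,4-dimethyl-2,2-di(propan-2-yl)-4H-1,3,2-benzodioxasilocin-8-yl]ethan-1-one. This is the acetophenone in which C3' carries a (Z)-CH=CH–CMe2–O– chain whose oxygen is bridged through Si(iPr)2 to O4', giving an eight-membered ring; 2'-OH is free.
Conditions: Pd2(dba)3 (5 mol %), [HP(t-Bu)3]BF4 (12 mol %), Cy2NMe (3 equiv), 1,4-dioxane (5 mM), 70 °C
Reagents that add atoms: none
Why: Proposed new method: a temporary silaketal tether turns the normally E-selective Mizoroki–Heck arylation of 2-methylbut-3-en-2-ol into an intramolecular 8-endo-trig Heck cyclisation — oxidative addition into the C–I bond, syn-carbopalladation with the aryl group going to the terminal CH2 (the internal carbon is neopentyl-like, so 7-exo is disfavoured, as in the intermolecular reaction), then syn-β-hydride elimination of a benzylic hydrogen (the other β-carbon is quaternary, so no chain-walking) inside the eight-membered ring, where only the cis (Z) endocyclic alkene is geometrically possible; the closest known reaction types are the intermolecular Heck reaction of aryl iodides with 2-methylbut-3-en-2-ol (E products), endo-selective intramolecular Heck closures of benzo-fused eight-membered rings, and temporary silicon-tether ring closures used to enforce Z-alkenes.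

**Step 5**
Reactants: 7, the cyclic silaketal methyl ketone from step 4; 8, 4-[(tert-butyldimethylsilyl)oxy]benzaldehyde
Product: 9, (2E)-3-{4-[(tert-butyldimethylsilyl)oxy]phenyl}-1-[(5Z)-7-hydroxy-9-methoxy-4,4-dimethyl-2,2-di(propan-2-yl)-4H-1,3,2-benzodioxasilocin-8-yl]prop-2-en-1-one
Conditions: LiHMDS (3.5 equiv), THF, −78 °C; then 8 (1.2 equiv), −78 °C → rt; pH 7 buffer quench
Reagents that add atoms: aldehyde 8, `CC(C)(C)[Si](C)(C)Oc1ccc(C=O)cc1`
Why: Claisen–Schmidt (aldol) condensation through the lithium phenoxide/enolate dianion with E1cB loss of hydroxide on warming; the non-nucleophilic, hydroxide-free base leaves both aryl silyl ethers and the Z-alkene untouched, and the conjugated enone forms as the thermodynamic E isomer.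

**Step 6**
Reactants: 9, the doubly silyl-protected chalcone from step 5
Product: 10, (2E)-1-{2,4-dihydroxy-3-[(1Z)-3-hydroxy-3-methylbut-1-en-1-yl]-6-methoxyphenyl}-3-(4-hydroxyphenyl)prop-2-en-1-one
Conditions: TBAF (6 equiv), AcOH (6 equiv), THF, 0 °C → rt; neutral work-up, Et3N-deactivated silica or reverse-phase purification
Reagents that add atoms: none
Why: Fluoride-mediated desilylation (both ArO–Si bonds cleave first, then the tert-alkoxy fluorosilane via a pentacoordinate silicate); the AcOH buffer keeps the medium near neutral, avoiding acid-promoted cyclisation to the 2,2-dimethylchromene and base-promoted chalcone-to-flavanone closure, and neither alkene geometry is affected.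

## Compound list

1 | 1-(2,4-dihydroxy-6-methoxyphenyl)ethan-1-one | `COc1cc(O)cc(O)c1C(C)=O` | starting material
2 | 1-(2,4-dihydroxy-3-iodo-6-methoxyphenyl)ethan-1-one | `COc1cc(O)c(I)c(O)c1C(C)=O` | intermediate
3 | dichlorodi(propan-2-yl)silane | `CC(C)[Si](Cl)(Cl)C(C)C` | starting material
4 | 2-methylbut-3-en-2-ol | `CC(C)(O)C=C` | starting material
5 | chloro[(2-methylbut-3-en-2-yl)oxy]di(propan-2-yl)silane | `C=CC(C)(C)O[Si](Cl)(C(C)C)C(C)C` | intermediate
6 | 1-[2-hydroxy-3-iodo-6-methoxy-4-({[(2-methylbut-3-en-2-yl)oxy]di(propan-2-yl)silyl}oxy)phenyl]ethan-1-one | `COc1cc(O[Si](OC(C)(C)C=C)(C(C)C)C(C)C)c(I)c(O)c1C(C)=O` | intermediate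
7 | 1-[(5Z)-7-hydroxy-9-methoxy-4,4-dimethyl-2,2-di(propan-2-yl)-4H-1,3,2-benzodioxasilocin-8-yl]ethan-1-one | `COc1cc2O[Si](C(C)C)(C(C)C)OC(C)(C)/C=C\c2c(O)c1C(C)=O` | intermediate
8 | 4-[(tert-butyldimethylsilyl)oxy]benzaldehyde | `CC(C)(C)[Si](C)(C)Oc1ccc(C=O)cc1` | starting material
9 | (2E)-3-{4-[(tert-butyldimethylsilyl)oxy]phenyl}-1-[(5Z)-7-hydroxy-9-methoxy-4,4-dimethyl-2,2-di(propan-2-yl)-4H-1,3,2-benzodioxasilocin-8-yl]prop-2-en-1-one | `COc1cc2O[Si](C(C)C)(C(C)C)OC(C)(C)/C=C\c2c(O)c1C(=O)/C=C/c1ccc(O[Si](C)(C)C(C)(C)C)cc1` | intermediate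
10 | (2E)-1-{2,4-dihydroxy-3-[(1Z)-3-hydroxy-3-methylbut-1-en-1-yl]-6-methoxyphenyl}-3-(4-hydroxyphenyl)prop-2-en-1-one | `COc1cc(O)c(/C=C\C(C)(C)O)c(O)c1C(=O)/C=C/c1ccc(O)cc1` | target

## Summary

Total steps: 6 (step 2 is a one-step side branch that makes the tether reagent).
Longest linear sequence: 5 steps (1 → 2 → 6 → 7 → 9 → 10).

Steps most likely to fail:

1. **Step 4 (proposed new tethered 8-endo Heck).** Risks are medium-ring closure losing to oligomerisation, proto-deiodination or 7-exo closure. Fallback (known chemistry): Suzuki–Miyaura coupling of unprotected iodide 2 with a preformed (Z)-alkenylboronate, (Z)-2-methyl-4-(pinacolboryl)but-3-en-2-ol, made by Z-selective trans-hydroboration of O-protected 2-methylbut-3-yn-2-ol. Closing the resulting Z-hydroxyalkenyl phenol with iPr2Si(OTf)2/2,6-lutidine then re-enters the route at 7.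

2. **Step 5 (LiHMDS Claisen–Schmidt).** Risks are stalling at the β-hydroxy ketone, silyl loss, or flavanone formation on work-up. Fallback: move the condensation ahead of the tether. Protect 2 as its 4'-O-MOM ether, run a classical KOH/EtOH Claisen–Schmidt with 4-(methoxymethoxy)benzaldehyde, and remove both MOM groups with HCl/MeOH while no acid-labile group is present. Then silylate the 4'- and 4-OH groups with 5, run the tethered Heck on the iodochalcone, and finish with fluoride.

3. **Step 1 (iodination regioselectivity, C3' versus C5', and di-iodination).** Fallback: fix the iodine position by symmetry. Convert 5-methoxyresorcinol to its bis-MOM ether, lithiate between the two OMOM groups (n-BuLi) and quench with I2, then remove the MOM groups. C-acetylation (Ac2O/BF3·OEt2 or Hoesch) of the resulting 2-iodo-5-methoxyresorcinol, whose two free ring positions are equivalent, gives 2 unambiguously.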